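The route rests on building the phloroglucinol ring A last. Its C5–C6–C7–C8 carbons, with the geranyl group already on C6, correspond to methyl 2-geranylacetoacetate, and C4a=C8a is the enone double bond of a 2-aryl-3-silyloxy-2,3-dihydropyran-4-one that already is ring C with C2 and C3 in place. A Diels–Alder reaction of the derived 1,3-bis(silyloxy)diene with the 5-bromo enone, followed by loss of HBr and methoxytrimethylsilane, should form C8–C8a and C5–C4a and deliver the 6-geranylphloroglucinol in one operation, its regiochemistry fixed by ring C. The hydroxyls at C3 and C3' travel as TBS ethers, so one buffered fluoride step completes the synthesis.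

Key step: step 9

Remark: the 3'-hydroxyl is protected as a TBS ether and not as an acetal, so that no acid has to meet the geranylphloroglucinol at the end and one fluoride step frees both hydroxyls.
Remark: a diene made from 4-methoxybut-3-en-2-one has no oxygen on its CH2 terminus, so the C3 oxygen of ring C is introduced after the hetero-Diels–Alder step by Rubottom oxidation; the silyloxydiene itself is bought.
Remark: before C3 carries oxygen the required enone is S at C2 (aryl outranks CH2); the same spatial arrangement becomes 2R once C3 is oxygenated.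
Assumption: (S)-BINOL is taken to direct the diene to the Si face of the aldehyde, by analogy with other BINOL/Ti(OiPr)4 additions to aryl aldehydes; the ligand antipode would be used if the sense proved opposite.
Remark: an amidine base is written into the key step because the hydrogen at C8a is not acidic and a strictly neutral medium offers no pathway for loss of HBr.

Step 1
Reactants: 1 isovanillin
Product: 2 3-(tert-butyldimethylsilyloxy)-4-methoxybenzaldehyde
Conditions: TBSCl, imidazole, DMF, rt
Reagents that add atoms: tert-butyldimethylsilyl chloride, CC(C)(C)[Si](C)(C)Cl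
Why: Standard silylation of a phenol; the aryl silyl ether tolerates the acidic, basic and oxidising steps that follow and falls to fluoride at the end.

Step 2
Reactants: 2 3-(tert-butyldimethylsilyloxy)-4-methoxybenzaldehyde; 3 (E)-1-methoxy-3-(trimethylsilyloxy)buta-1,3-diene
Product: 5 (S)-2-[3-(tert-butyldimethylsilyloxy)-4-methoxyphenyl]-2,3-dihydro-4H-pyran-4-one, via silyl aldol adduct 4 (not isolated)
Conditions: (S)-BINOL (20 mol%), Ti(OiPr)4 (10 mol%), 4 Å MS, Et2O, −20 °C; then CF3CO2H, CH2Cl2, 0 °C
Reagents that add atoms: none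
Why: Catalytic asymmetric hetero-Diels–Alder reaction in its Mukaiyama aldol/cyclisation form, in which the chiral titanium BINOLate differentiates the aldehyde faces and sets C2 as S, and acid closes the ring with loss of methanol.

Step 3
Reactants: 5 (S)-2-[3-(tert-butyldimethylsilyloxy)-4-methoxyphenyl]-2,3-dihydro-4H-pyran-4-one
Product: 8 (2R,3R)-2-[3-(tert-butyldimethylsilyloxy)-4-methoxyphenyl]-3-hydroxy-2,3-dihydro-4H-pyran-4-one, via silyl dienol ether 6 (not isolated), via silyloxy epoxide 7 (not isolated)
Conditions: LiN(SiMe3)2, Me3SiCl, THF, −78 °C; then dimethyldioxirane, acetone/CH2Cl2, −78 → −30 °C; then AcOH, THF/H2O, 0 °C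
Reagents that add atoms: dimethyldioxirane, CC1(C)OO1
Why: Rubottom oxidation, in which deprotonation is possible only at C3, the dioxirane attacks the more electron-rich C3=C4 bond of the silyl dienol ether from the face opposite the C2 aryl group, and opening of the silyloxy oxirane gives the ketol with C3 trans to the aryl group (3R).

Step 4
Reactants: 8 (2R,3R)-2-[3-(tert-butyldimethylsilyloxy)-4-methoxyphenyl]-3-hydroxy-2,3-dihydro-4H-pyran-4-one
Product: 9 (2R,3R)-3-(tert-butyldimethylsilyloxy)-2-[3-(tert-butyldimethylsilyloxy)-4-methoxyphenyl]-2,3-dihydro-4H-pyran-4-one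
Conditions: TBSOTf, 2,6-lutidine, CH2Cl2, −78 → 0 °C
Reagents that add atoms: tert-butyldimethylsilyl triflate, CC(C)(C)[Si](C)(C)OS(=O)(=O)C(F)(F)F
Why: Silylation of a hindered secondary alcohol with a silyl triflate and a weak hindered base, which leaves both stereocentres untouched.

Step 5
Reactants: 9 (2R,3R)-3-(tert-butyldimethylsilyloxy)-2-[3-(tert-butyldimethylsilyloxy)-4-methoxyphenyl]-2,3-dihydro-4H-pyran-4-one
Product: 10 (2R,3R)-5-bromo-3-(tert-butyldimethylsilyloxy)-2-[3-(tert-butyldimethylsilyloxy)-4-methoxyphenyl]-2,3-dihydro-4H-pyran-4-one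
Conditions: NBS (1.05 equiv), CH2Cl2, 0 °C → rt, dark
Reagents that add atoms: N-bromosuccinimide, O=C1CCC(=O)N1Br
Why: Electrophilic α-bromination of a vinylogous ester, whose enol-ether carbon C5 is the most nucleophilic site, with loss of the C5 proton restoring the enone; cold, stoichiometric reagent spares the aryl ring.

Step 6
Reactants: 11 methyl acetoacetate; 12 geranyl bromide
Product: 13 methyl 2-geranylacetoacetate
Conditions: NaH, THF, 0 °C; then 12, 0 °C → rt (11 in excess)
Reagents that add atoms: none
Why: SN2 C-alkylation of the acetoacetate enolate by a primary allylic bromide, which keeps the E double bond; excess 11 suppresses dialkylation.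

Step 7
Reactants: 13 methyl 2-geranylacetoacetate
Product: 14 methyl 2-geranyl-3-(trimethylsilyloxy)but-2-enoate
Conditions: Me3SiCl, Et3N, PhMe, rt
Reagents that add atoms: chlorotrimethylsilane, C[Si](C)(C)Cl
Why: O-silylation of the enolised β-keto ester under soft enolisation conditions, the usual first stage in making 1,3-bis(silyloxy)dienes from 2-alkylacetoacetates.

Step 8
Reactants: 14 methyl 2-geranyl-3-(trimethylsilyloxy)but-2-enoate
Product: 15 2-geranyl-1-methoxy-1,3-bis(trimethylsilyloxy)buta-1,3-diene
Conditions: LiN(iPr)2, THF, −78 °C; then Me3SiCl, −78 → 0 °C; crude product used at once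
Reagents that add atoms: chlorotrimethylsilane, C[Si](C)(C)Cl
Why: γ-Deprotonation of the silyl enol ether ester to the dienolate and O-silylation of the ester oxygen give the bis(silyloxy)diene; the allylic geranyl protons are far less acidic.

Step 9
Reactants: 10 (2R,3R)-5-bromo-3-(tert-butyldimethylsilyloxy)-2-[3-(tert-butyldimethylsilyloxy)-4-methoxyphenyl]-2,3-dihydro-4H-pyran-4-one; 15 2-geranyl-1-methoxy-1,3-bis(trimethylsilyloxy)buta-1,3-diene
Product: 18 (2R,3R)-3,3'-bis-O-(tert-butyldimethylsilyl)-4'-O-methyldiplacol, via bromo cycloadduct 16 (not isolated), via 7-O-trimethylsilyl ether 17 (not isolated)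
Conditions: 15 (2.5 equiv), PhMe, 20 → 80 °C; then DBU, −20 → 0 °C; then aq citric acid, THF, 0 °C
Reagents that add atoms: none
Why: Proposed new method: the CH2 terminus of the push–pull diene 15 should bond to the β-carbon of the bromo vinylogous ester 10 (C8–C8a) and its ketene-acetal carbon to the brominated α-carbon (C5–C4a), as an asynchronous [4+2] cycloaddition or as a Mukaiyama–Michael addition whose zwitterion collapses, to give 16; DBU then removes HBr across C4a–C8a, the mixed methyl silyl ketal at C5 collapses with loss of methoxytrimethylsilane, enolisation gives the phloroglucinol 17 and dilute acid frees the 7-hydroxyl. The closest known reactions are the Diels–Alder/aromatisation of 1-alkoxy-1,3-bis(silyloxy)dienes with haloquinones and the use of 2-bromocycloalkenones as cycloalkynone equivalents (cycloaddition, then amine-induced dehydrobromination); an α-bromo enone carrying a β-oxygen has not been used in this way. Ring A closes as a six-membered carbocycle by [4+2] cycloaddition (in the stepwise variant by 6-(enolexo)-exo-trig attack of C4a on the dioxy-stabilised cationic carbon C5). No stereocentre is created, because the sp3 centres at C4a, C5 and C8a vanish on aromatisation and the diene face is therefore irrelevant, while C2 and C3 are not involved. The step needs regioselectivity, which the matched polarisation of the two partners secures (the geranyl carbon ends between the new hydroxyls, at C6), and loss of bromide from C4a in preference to β-elimination of the ring oxygen from C8a, for which the cycloaddition is run without base and the amidine is added only cold and briefly; the 4'-methoxy group (no quinone methide) and the thermodynamically preferred trans arrangement guard C2 and C3.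

Step 10
Reactants: 18 (2R,3R)-3,3'-bis-O-(tert-butyldimethylsilyl)-4'-O-methyldiplacol
Product: 19 4'-O-methyldiplacol
Conditions: HF·pyridine, pyridine, THF, 0 °C → rt
Reagents that add atoms: none
Why: Fluoride-induced cleavage of the aryl and the secondary alkyl silyl ether in a pyridine-buffered medium, which should neither epimerise C2 or C3 nor cyclise the geranyl group onto a phenol.

Compound list
1 | isovanillin (3-hydroxy-4-methoxybenzaldehyde) | COc1ccc(C=O)cc1O | starting material
2 | 3-(tert-butyldimethylsilyloxy)-4-methoxybenzaldehyde | COc1ccc(C=O)cc1O[Si](C)(C)C(C)(C)C | intermediate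
3 | (E)-1-methoxy-3-(trimethylsilyloxy)buta-1,3-diene | CO/C=C/C(=C)O[Si](C)(C)C | starting material
4 | (S,E)-5-[3-(tert-butyldimethylsilyloxy)-4-methoxyphenyl]-1-methoxy-5-(trimethylsilyloxy)pent-1-en-3-one | COc1ccc([C@H](CC(=O)/C=C/OC)O[Si](C)(C)C)cc1O[Si](C)(C)C(C)(C)C | intermediate (not isolated)
5 | (S)-2-[3-(tert-butyldimethylsilyloxy)-4-methoxyphenyl]-2,3-dihydro-4H-pyran-4-one | COc1ccc([C@H]2OC=CC(=O)C2)cc1O[Si](C)(C)C(C)(C)C | intermediate
6 | (S)-2-[3-(tert-butyldimethylsilyloxy)-4-methoxyphenyl]-4-(trimethylsilyloxy)-2H-pyran | COc1ccc([C@H]2OC=CC(O[Si](C)(C)C)=C2)cc1O[Si](C)(C)C(C)(C)C | intermediate (not isolated)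
7 | 3,4-epoxide of 6, epoxide oxygen on the ring face opposite the aryl group | COc1ccc([C@H]2OC=C[C@]3(O[Si](C)(C)C)O[C@H]23)cc1O[Si](C)(C)C(C)(C)C | intermediate (not isolated)
8 | (2R,3R)-2-[3-(tert-butyldimethylsilyloxy)-4-methoxyphenyl]-3-hydroxy-2,3-dihydro-4H-pyran-4-one | COc1ccc([C@H]2OC=CC(=O)[C@@H]2O)cc1O[Si](C)(C)C(C)(C)C | intermediate
9 | (2R,3R)-3-(tert-butyldimethylsilyloxy)-2-[3-(tert-butyldimethylsilyloxy)-4-methoxyphenyl]-2,3-dihydro-4H-pyran-4-one | COc1ccc([C@H]2OC=CC(=O)[C@@H]2O[Si](C)(C)C(C)(C)C)cc1O[Si](C)(C)C(C)(C)C | intermediate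
10 | (2R,3R)-5-bromo-3-(tert-butyldimethylsilyloxy)-2-[3-(tert-butyldimethylsilyloxy)-4-methoxyphenyl]-2,3-dihydro-4H-pyran-4-one | COc1ccc([C@H]2OC=C(Br)C(=O)[C@@H]2O[Si](C)(C)C(C)(C)C)cc1O[Si](C)(C)C(C)(C)C | intermediate
11 | methyl acetoacetate | COC(=O)CC(C)=O | starting material
12 | geranyl bromide | CC(C)=CCC/C(C)=C/CBr | starting material
13 | methyl 2-geranylacetoacetate (methyl (E)-2-acetyl-5,9-dimethyldeca-4,8-dienoate, racemic at C2) | COC(=O)C(C/C=C(\C)CCC=C(C)C)C(C)=O | intermediate
14 | methyl 2-geranyl-3-(trimethylsilyloxy)but-2-enoate (enol-ether geometry not controlled) | COC(=O)C(C/C=C(\C)CCC=C(C)C)=C(C)O[Si](C)(C)C | intermediate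
15 | 2-geranyl-1-methoxy-1,3-bis(trimethylsilyloxy)buta-1,3-diene (ketene-acetal geometry not controlled and without consequence) | COC(O[Si](C)(C)C)=C(C/C=C(\C)CCC=C(C)C)C(=C)O[Si](C)(C)C | intermediate
16 | cis-fused cycloadduct: (2R,3R)-4a-bromo-6-geranyl-5-methoxy-5,7-bis(trimethylsilyloxy)-4a,5,8,8a-tetrahydro derivative of the protected flavanonol (mixture at C4a, C5, C8a) | COc1ccc([C@H]2OC3CC(O[Si](C)(C)C)=C(C/C=C(\C)CCC=C(C)C)C(OC)(O[Si](C)(C)C)C3(Br)C(=O)[C@@H]2O[Si](C)(C)C(C)(C)C)cc1O[Si](C)(C)C(C)(C)C | intermediate (not isolated)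
17 | 7-O-trimethylsilyl ether of 18 | COc1ccc([C@H]2Oc3cc(O[Si](C)(C)C)c(C/C=C(\C)CCC=C(C)C)c(O)c3C(=O)[C@@H]2O[Si](C)(C)C(C)(C)C)cc1O[Si](C)(C)C(C)(C)C | intermediate (not isolated)
18 | (2R,3R)-3,3'-bis-O-(tert-butyldimethylsilyl)-4'-O-methyldiplacol | COc1ccc([C@H]2Oc3cc(O)c(C/C=C(\C)CCC=C(C)C)c(O)c3C(=O)[C@@H]2O[Si](C)(C)C(C)(C)C)cc1O[Si](C)(C)C(C)(C)C | intermediate
19 | 4'-O-methyldiplacol, (2R,3R)-6-geranyl-3,5,7-trihydroxy-2-(3-hydroxy-4-methoxyphenyl)chroman-4-one | COc1ccc([C@H]2Oc3cc(O)c(C/C=C(\C)CCC=C(C)C)c(O)c3C(=O)[C@@H]2O)cc1O | target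

Total step count: 10
Longest linear sequence: 7 steps (steps 1, 2, 3, 4, 5, 9, 10); the diene branch (steps 6, 7, 8) joins at step 9.

Steps most likely to fail

1. Step 9 (Proposed new method). The β-oxygenated bromo enone may be too weak a dienophile, so that the diene is lost to silyl migration or hydrolysis before it adds. After addition, base may open ring C by β-elimination of the ring oxygen from C8a, or bromine may be lost reductively, instead of HBr being eliminated. Fallback (known chemistry; it gives up the benzannulation and the regiocontrol that ring C provides): it sets out from isovanillin 1 and geranyl bromide 12 and comes back at target 19. Commercial 2,4,6-trihydroxyacetophenone would be C-geranylated with 12 (K2CO3, acetone, reflux) to 1-(3-geranyl-2,4,6-trihydroxyphenyl)ethanone F1 and converted into 1-[3-geranyl-2,4,6-tris(methoxymethoxy)phenyl]ethanone F2 (NaH, MOMCl, DMF). Isovanillin 1 would give 4-methoxy-3-(methoxymethoxy)benzaldehyde F3 (MOMCl, iPr2NEt, CH2Cl2). Claisen–Schmidt condensation of F2 with F3 (KOH, EtOH, rt) would give the (E)-chalcone F4, and Juliá–Colonna epoxidation (poly-L-leucine, urea–H2O2, DBU, THF) the (αR,βS)-epoxy ketone F5. HCl in MeOH would then remove the four MOM groups and let an ortho-phenol open the oxirane at the benzylic carbon with inversion, giving the trans-dihydroflavonol 19. Either ortho-hydroxyl can close, so the 8-geranyl isomer of the target F6 would form alongside and would have to be separated.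

2. Step 2. Addition to the electron-rich, deactivated aldehyde may be slow, so that the uncatalysed background reaction erodes the enantioselectivity. Fallback: it sets out from aldehyde 2 and comes back at enone 5. Commercial (E)-4-methoxybut-3-en-2-one would be enolised with Ipc2BCl and iPr2NEt (Et2O, −78 °C; the reagent antipode that directs attack to the Si face of 2) and added to 2. Oxidative work-up (H2O2, pH 7 buffer) would give (S,E)-5-[3-(tert-butyldimethylsilyloxy)-4-methoxyphenyl]-5-hydroxy-1-methoxypent-1-en-3-one F7, which would cyclise with loss of methanol (pyridinium p-toluenesulfonate, CH2Cl2, rt) to 5. A stoichiometric, reagent-controlled boron aldol addition thus replaces the catalytic step.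

3. Step 3. The silyl dienol ether is a 2H-pyran that may undergo electrocyclic ring opening and reclosure, which would scramble C2, or the oxidant may attack the C5=C6 enol ether instead of C3=C4. Fallback: it sets out from enone 5 and comes back at ketol 8. Mn(OAc)3 in benzene at reflux would acetoxylate the α'-position C3 trans to the aryl group, giving (2R,3R)-3-acetoxy-2-[3-(tert-butyldimethylsilyloxy)-4-methoxyphenyl]-2,3-dihydro-4H-pyran-4-one F8. Pig liver esterase in pH 7 phosphate buffer/acetone would then release 8 without base, so that no silyl dienol ether is formed at all.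

Further compounds
F1 | step 9 | 1-(3-geranyl-2,4,6-trihydroxyphenyl)ethanone | CC(=O)c1c(O)cc(O)c(C/C=C(\C)CCC=C(C)C)c1O
F2 | step 9 | 1-[3-geranyl-2,4,6-tris(methoxymethoxy)phenyl]ethanone | CC(=O)c1c(OCOC)cc(OCOC)c(C/C=C(\C)CCC=C(C)C)c1OCOC
F3 | step 9 | 4-methoxy-3-(methoxymethoxy)benzaldehyde | COCOc1cc(C=O)ccc1OC
F4 | step 9 | (E)-1-[3-geranyl-2,4,6-tris(methoxymethoxy)phenyl]-3-[4-methoxy-3-(methoxymethoxy)phenyl]prop-2-en-1-one | COCOc1cc(/C=C/C(=O)c2c(OCOC)cc(OCOC)c(C/C=C(\C)CCC=C(C)C)c2OCOC)ccc1OC
F5 | step 9 | (αR,βS)-epoxide of chalcone F4 | COCOc1cc([C@@H]2O[C@H]2C(=O)c2c(OCOC)cc(OCOC)c(C/C=C(\C)CCC=C(C)C)c2OCOC)ccc1OC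
F6 | step 9 | (2R,3R)-8-geranyl-3,5,7-trihydroxy-2-(3-hydroxy-4-methoxyphenyl)chroman-4-one | COc1ccc([C@H]2Oc3c(C/C=C(\C)CCC=C(C)C)c(O)cc(O)c3C(=O)[C@@H]2O)cc1O
F7 | step 2 | (S,E)-5-[3-(tert-butyldimethylsilyloxy)-4-methoxyphenyl]-5-hydroxy-1-methoxypent-1-en-3-one | COc1ccc([C@@H](O)CC(=O)/C=C/OC)cc1O[Si](C)(C)C(C)(C)C
F8 | step 3 | (2R,3R)-3-acetoxy-2-[3-(tert-butyldimethylsilyloxy)-4-methoxyphenyl]-2,3-dihydro-4H-pyran-4-one | COc1ccc([C@H]2OC=CC(=O)[C@@H]2OC(C)=O)cc1O[Si](C)(C)C(C)(C)C
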